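A direct plan would join two bought arenes at the ether oxygen: 5-iodoresorcinol (A1) would be monobenzylated, pivaloylated and oxidised to [3-(benzyloxy)-5-(pivaloyloxy)phenyl](2,4,6-trimethoxyphenyl)iodonium tosylate (A2), which would O-arylate the 4-OH of 3,4,5-trihydroxybenzaldehyde (A3); benzylation, Dakin oxidation with ester cleavage, bis-sulfation and hydrogenolysis would finish.
- The monobenzylation of the symmetric diol A1 would differentiate the oxygens of ring A only statistically.
- The O-arylation of A3 by A2 would need a di-ortho-substituted phenoxide of an unprotected triol to couple site-selectively, without close precedent, and would spend a trimethoxyphenyl ligand.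
- The pivalate on/off and the aldehyde-to-phenol detour would be protecting-group and redox steps that build no bond of the skeleton.

**Retrosynthetic overview**
Ring A (C1–O–aryl, C3–OH, C5–OSO3H, all meta) would be built, not bought and desymmetrised: a thermal benzannulation inserts the two carbons of an aryloxyacetylene (ring B–O–C≡CH, future C1 and C6) into a 3-alkoxycyclobutenone (future C2 to C5). This forms the C1–C2 and C5–C6 bonds and delivers the three oxygens already differentiated as aryl ether, 4-methoxybenzyl ether and free phenol.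
Ring B exists first: its 1,2,3,5-tetraoxygenated pattern comes from 3,5-bis(benzyloxy)phenol by para-oxidation to the quinone, and the hindered and open hydroquinone hydroxyls are told apart by a bulky silyl chloride. The ether oxygen is bonded to a two-carbon unit from trichloroethylene, not to an arene.
No statistical monoprotection, no O-arylation and no aldehyde or pivalate detour would be needed; the one temporary group (silyl) falls in the work-up of the key step.

Key step: step 6

Remark: the target is drawn as the free bis(hydrogen sulfate); the route makes the dipotassium salt and protonates it only in the last operation, since aryl hydrogen sulfates are handled best as salts.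

Step 1
Reactants: 1 3,5-bis(benzyloxy)phenol
Product: 2 2,6-bis(benzyloxy)-1,4-benzoquinone
Conditions: (KO3S)2NO (2.5 equiv), KH2PO4, acetone/H2O, 0 °C to rt
Reagents that add atoms: potassium nitrosodisulfonate, [K+].[K+].[O]N(S(=O)(=O)[O-])S(=O)(=O)[O-]
Why: Teuber oxidation of a phenol with a free para position by the nitrosodisulfonate radical, which oxygenates the para carbon (the one flanked by both benzyloxy groups) and so turns the 1,3,5-pattern of 1 into the 1,2,3,5-tetraoxygenated pattern of ring B.

Step 2
Reactants: 2 2,6-bis(benzyloxy)-1,4-benzoquinone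
Product: 4 2,6-bis(benzyloxy)-4-[(triisopropylsilyl)oxy]phenol, via 2,6-bis(benzyloxy)benzene-1,4-diol 3 (not isolated)
Conditions: Na2S2O4, EtOAc/H2O, rt; organic phase dried and concentrated under N2; then iPr3SiCl (1.05 equiv), imidazole (2.2 equiv), CH2Cl2, 0 °C
Reagents that add atoms: chlorotriisopropylsilane, CC(C)[Si](Cl)(C(C)C)C(C)C
Why: Dithionite reduction of the quinone followed by silyl ether formation under steric control: the C4 hydroxyl, open and the more acidic one, takes the bulky silyl group, while the C1 hydroxyl between the two benzyloxy groups stays free for the ether link.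

Step 3
Reactants: 4 2,6-bis(benzyloxy)-4-[(triisopropylsilyl)oxy]phenol
Product: 5 1,3-bis(benzyloxy)-2-{[(E)-1,2-dichloroethenyl]oxy}-5-[(triisopropylsilyl)oxy]benzene
Conditions: Cl2C=CHCl (1.5 equiv), K2CO3 (2 equiv), DMF, 70 °C
Reagents that add atoms: trichloroethylene, ClC=C(Cl)Cl
Why: Base-mediated vinylation of a phenol with trichloroethylene (anti addition of the phenoxide to dichloroacetylene formed in situ, hence the E isomer), a small linear electrophile that a di-ortho-substituted phenoxide can reach, which ties the ether oxygen to the carbon that will become C1 of ring A.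

Step 4
Reactants: 5 1,3-bis(benzyloxy)-2-{[(E)-1,2-dichloroethenyl]oxy}-5-[(triisopropylsilyl)oxy]benzene
Product: 7 1,3-bis(benzyloxy)-2-(ethynyloxy)-5-[(triisopropylsilyl)oxy]benzene, via lithium aryloxyacetylide 6 (not isolated)
Conditions: n-BuLi (2.3 equiv), THF, −78 °C to −40 °C; H2O quench at −78 °C; used within a day
Reagents that add atoms: none
Why: Ynol ether synthesis from a 1,2-dichlorovinyl ether: vinylic deprotonation and β-elimination of LiCl give the chloroalkyne, lithium–chlorine exchange gives acetylide 6, and protonation gives the terminal alkyne, while benzyl and silyl ethers tolerate n-BuLi at −78 °C.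

Step 5
Reactants: 8 cyclobutane-1,3-dione
Product: 9 3-[(4-methoxybenzyl)oxy]cyclobut-2-en-1-one
Conditions: 4-MeOC6H4CH2OH (1.1 equiv), PPh3, DIAD, THF, 0 °C to rt
Reagents that add atoms: 4-methoxybenzyl alcohol, COc1ccc(CO)cc1
Why: Mitsunobu O-alkylation of a strongly acidic cyclic 1,3-dione through its enol (3-hydroxycyclobutenone), which gives the vinylogous ester under neutral conditions at room temperature and spares the strained ring.

Step 6
Reactants: 7 1,3-bis(benzyloxy)-2-(ethynyloxy)-5-[(triisopropylsilyl)oxy]benzene; 9 3-[(4-methoxybenzyl)oxy]cyclobut-2-en-1-one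
Product: 11 3-[2,6-bis(benzyloxy)-4-hydroxyphenoxy]-5-[(4-methoxybenzyl)oxy]phenol, via silyl ether phenol 10 (not isolated)
Conditions: 9 (1.5 equiv), toluene, 100 °C, N2, sealed; then KOH, MeOH/THF/H2O, 50 °C; aq. HCl to pH 5
Reagents that add atoms: none
Why: Danheiser benzannulation: 9 opens thermally (4π electrocyclic, reversible) to the 3-alkoxy vinylketene, which adds the ynol ether in a [2+2] cycloaddition; the 4-vinylcyclobutenone so formed opens again (4π) to a dienylketene that closes ring A by a thermal 6π electrocyclisation and tautomerises to phenol 10. The closest known reactions are the thermal benzannulations of cyclobutenones with alkoxy- and silyloxyalkynes that give resorcinol monoethers. The step needs regiocontrol: the nucleophilic terminal carbon of the ynol ether bonds to the ketene carbonyl carbon and the oxygen-bearing carbon to the ketene α-carbon, fixed by the polarisation of both partners, so the new OH (C5), the aryloxy group (C1) and the 4-methoxybenzyl ether (C3) end up mutually meta; a direct [4+2] path would give the same isomer, since C2, C4 and C6 all carry hydrogen. No stereocentre is formed. The aryl ynol ether has no β-hydrogen on the oxygen substituent, so it cannot lose an alkene to a ketene on heating. KOH in the same pot cleaves the silyl ether and any aryl ester formed from 10 and excess vinylketene, which frees exactly the two hydroxyls to be sulfated.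

Step 7
Reactants: 11 3-[2,6-bis(benzyloxy)-4-hydroxyphenoxy]-5-[(4-methoxybenzyl)oxy]phenol
Product: 13 dipotassium 3-[2,6-bis(benzyloxy)-4-(sulfonatooxy)phenoxy]-5-[(4-methoxybenzyl)oxy]phenyl sulfate, via bis(pyridinium) bis-sulfate 12 (not isolated)
Conditions: SO3·pyridine (6 equiv), pyridine, 45 °C; then 1 M KOH to pH 8; C18 chromatography (H2O/MeOH)
Reagents that add atoms: sulfur trioxide–pyridine complex, O=S(=O)([O-])[n+]1ccccc1; potassium hydroxide, [K+].[OH-]
Why: O-sulfonation of phenols with a sulfur trioxide–amine complex, for which only the two free, unhindered hydroxyls (C5–OH of ring A and the para OH of ring B) are available, followed by neutralisation to the dipotassium salt.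

Step 8
Reactants: 13 dipotassium 3-[2,6-bis(benzyloxy)-4-(sulfonatooxy)phenoxy]-5-[(4-methoxybenzyl)oxy]phenyl sulfate
Product: 15 3-[2,6-dihydroxy-4-(sulfooxy)phenoxy]-5-hydroxyphenyl hydrogen sulfate (target), via dipotassium salt 14 (not isolated)
Conditions: H2 (1 atm), 10% Pd/C, MeOH/H2O 4:1, rt; filtration; 1 M HCl (2.0 equiv), 0 °C; C18 desalting, lyophilisation
Reagents that add atoms: none
Why: Catalytic hydrogenolysis of the two benzyl ethers and the 4-methoxybenzyl ether, to which aryl sulfate monoester salts and the diaryl ether are inert, followed by cold protonation of salt 14 to the free acid.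

## Compound list

1 | 3,5-bis(benzyloxy)phenol | Oc1cc(OCc2ccccc2)cc(OCc2ccccc2)c1 | starting material
2 | 2,6-bis(benzyloxy)-1,4-benzoquinone | O=C1C=C(OCc2ccccc2)C(=O)C(OCc2ccccc2)=C1 | intermediate
3 | 2,6-bis(benzyloxy)benzene-1,4-diol | Oc1cc(OCc2ccccc2)c(O)c(OCc2ccccc2)c1 | intermediate
4 | 2,6-bis(benzyloxy)-4-[(triisopropylsilyl)oxy]phenol | CC(C)[Si](Oc1cc(OCc2ccccc2)c(O)c(OCc2ccccc2)c1)(C(C)C)C(C)C | intermediate
5 | 1,3-bis(benzyloxy)-2-{[(E)-1,2-dichloroethenyl]oxy}-5-[(triisopropylsilyl)oxy]benzene | Cl/C=C(/Cl)Oc1c(OCc2ccccc2)cc(O[Si](C(C)C)(C(C)C)C(C)C)cc1OCc1ccccc1 | intermediate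
6 | lithium {2,6-bis(benzyloxy)-4-[(triisopropylsilyl)oxy]phenoxy}acetylide | [Li]C#COc1c(OCc2ccccc2)cc(O[Si](C(C)C)(C(C)C)C(C)C)cc1OCc1ccccc1 | intermediate
7 | 1,3-bis(benzyloxy)-2-(ethynyloxy)-5-[(triisopropylsilyl)oxy]benzene | C#COc1c(OCc2ccccc2)cc(O[Si](C(C)C)(C(C)C)C(C)C)cc1OCc1ccccc1 | intermediate
8 | cyclobutane-1,3-dione | O=C1CC(=O)C1 | starting material
9 | 3-[(4-methoxybenzyl)oxy]cyclobut-2-en-1-one | O=C1C=C(OCc2ccc(OC)cc2)C1 | intermediate
10 | 3-{2,6-bis(benzyloxy)-4-[(triisopropylsilyl)oxy]phenoxy}-5-[(4-methoxybenzyl)oxy]phenol | Oc1cc(OCc2ccc(OC)cc2)cc(Oc2c(OCc3ccccc3)cc(O[Si](C(C)C)(C(C)C)C(C)C)cc2OCc2ccccc2)c1 | intermediate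
11 | 3-[2,6-bis(benzyloxy)-4-hydroxyphenoxy]-5-[(4-methoxybenzyl)oxy]phenol | Oc1cc(OCc2ccc(OC)cc2)cc(Oc2c(OCc3ccccc3)cc(O)cc2OCc2ccccc2)c1 | intermediate
12 | bis(pyridinium) 3-[2,6-bis(benzyloxy)-4-(sulfonatooxy)phenoxy]-5-[(4-methoxybenzyl)oxy]phenyl sulfate | [O-]S(=O)(=O)Oc1cc(OCc2ccc(OC)cc2)cc(Oc2c(OCc3ccccc3)cc(OS(=O)(=O)[O-])cc2OCc2ccccc2)c1.c1cc[nH+]cc1.c1cc[nH+]cc1 | intermediate
13 | dipotassium 3-[2,6-bis(benzyloxy)-4-(sulfonatooxy)phenoxy]-5-[(4-methoxybenzyl)oxy]phenyl sulfate | [K+].[K+].[O-]S(=O)(=O)Oc1cc(OCc2ccc(OC)cc2)cc(Oc2c(OCc3ccccc3)cc(OS(=O)(=O)[O-])cc2OCc2ccccc2)c1 | intermediate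
14 | dipotassium 3-[2,6-dihydroxy-4-(sulfonatooxy)phenoxy]-5-hydroxyphenyl sulfate | [K+].[K+].[O-]S(=O)(=O)Oc1cc(O)cc(Oc2c(O)cc(OS(=O)(=O)[O-])cc2O)c1 | intermediate
15 | 3-[2,6-dihydroxy-4-(sulfooxy)phenoxy]-5-hydroxyphenyl hydrogen sulfate (CNP0460023.0) | O=S(=O)(O)Oc1cc(O)cc(Oc2c(O)cc(OS(=O)(=O)O)cc2O)c1 | target

Total step count: 8. Longest linear sequence: 7 (steps 1, 2, 3, 4, 6, 7, 8).

**Steps most likely to fail**

1. Step 6. The vinylketene may dimerise or acylate the product phenol faster than the hindered, only moderately nucleophilic aryl ynol ether traps it, or the terminal ynol ether may oligomerise at 100 °C. The fallback sets out from 4, comes back at 11, and makes the ether bond by cross-coupling instead of building ring A. Purchased 5-bromoresorcinol would be mono-alkylated with 4-methoxybenzyl chloride (K2CO3, DMF) to 3-bromo-5-[(4-methoxybenzyl)oxy]phenol F1 and silylated (iPr3SiCl, imidazole) to {3-bromo-5-[(4-methoxybenzyl)oxy]phenoxy}triisopropylsilane F2. A Buchwald–Hartwig-type diaryl ether coupling of F2 with phenol 4 (Pd(OAc)2, 2-di-tert-butylphosphino-2',4',6'-triisopropylbiphenyl, K3PO4, toluene, 100 °C) would give the bis-silyl diaryl ether F3. Bu4NF in THF would then cleave both silyl ethers to give 11.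

2. Step 4. The terminal aryloxyacetylene may oligomerise or add water during work-up and storage. The fallback sets out from 5, comes back at 11, and carries the alkyne terminus as a C–Si bond through the benzannulation. Acetylide 6 made from 5 would be quenched with Me3SiCl to the storable {[2,6-bis(benzyloxy)-4-(triisopropylsilyloxy)phenoxy]ethynyl}trimethylsilane F4. Benzannulation of F4 with 9 (toluene, 110 °C) would give 3-{2,6-bis(benzyloxy)-4-[(triisopropylsilyl)oxy]phenoxy}-5-[(4-methoxybenzyl)oxy]-2-(trimethylsilyl)phenol F5, with silicon between the OH and the aryloxy group. Bu4NF in wet THF at 50 °C would cleave the aryl C–Si bond of this very electron-rich ring (ipso-protodesilylation) and the silyl ether to give 11.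

3. Step 5. The strained dione may undergo C-alkylation or ring cleavage under the Mitsunobu conditions. The fallback sets out from 8, comes back at 9, and forms the ring C3–O bond instead of the O–CH2 bond. It would be an acid-catalysed vinylogous esterification of 8 with 4-methoxybenzyl alcohol (pyridinium 4-toluenesulfonate, benzene, azeotropic removal of water), an addition–elimination at the ring carbon. It makes no new compound.

## Further compounds

F1 | step 6 | 3-bromo-5-[(4-methoxybenzyl)oxy]phenol | Oc1cc(Br)cc(OCc2ccc(OC)cc2)c1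
F2 | step 6 | {3-bromo-5-[(4-methoxybenzyl)oxy]phenoxy}triisopropylsilane | CC(C)[Si](Oc1cc(Br)cc(OCc2ccc(OC)cc2)c1)(C(C)C)C(C)C
F3 | step 6 | (3-{2,6-bis(benzyloxy)-4-[(triisopropylsilyl)oxy]phenoxy}-5-[(4-methoxybenzyl)oxy]phenoxy)triisopropylsilane | CC(C)[Si](Oc1cc(OCc2ccc(OC)cc2)cc(Oc2c(OCc3ccccc3)cc(O[Si](C(C)C)(C(C)C)C(C)C)cc2OCc2ccccc2)c1)(C(C)C)C(C)C
F4 | step 4 | {[2,6-bis(benzyloxy)-4-(triisopropylsilyloxy)phenoxy]ethynyl}trimethylsilane | C[Si](C)(C)C#COc1c(OCc2ccccc2)cc(O[Si](C(C)C)(C(C)C)C(C)C)cc1OCc1ccccc1
F5 | step 4 | 3-{2,6-bis(benzyloxy)-4-[(triisopropylsilyl)oxy]phenoxy}-5-[(4-methoxybenzyl)oxy]-2-(trimethylsilyl)phenol | C[Si](C)(C)c1c(O)cc(OCc2ccc(OC)cc2)cc1Oc1c(OCc2ccccc2)cc(O[Si](C(C)C)(C(C)C)C(C)C)cc1OCc1ccccc1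
F0 | step 5 | none | none
A1 | direct plan | 5-iodobenzene-1,3-diol | Oc1cc(O)cc(I)c1
A2 | direct plan | [3-(benzyloxy)-5-(pivaloyloxy)phenyl](2,4,6-trimethoxyphenyl)iodonium 4-methylbenzenesulfonate | CC(C)(C)C(=O)Oc1cc(OCc2ccccc2)cc([I+]c2c(OC)cc(OC)cc2OC)c1.Cc1ccc(S(=O)(=O)[O-])cc1
A3 | direct plan | 3,4,5-trihydroxybenzaldehyde | O=Cc1cc(O)c(O)c(O)c1
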